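A direct plan would start from the bought ring, 3,4-dimethylfuran A1, and would lithiate and alkylate it twice (propyl, then dec-9-enyl) to reach 2-(dec-9-en-1-yl)-3,4-dimethyl-5-propylfuran A2; hydroformylation of A2 would give 11-(3,4-dimethyl-5-propylfuran-2-yl)undecanal A3, and A3 would be joined by a carbene-catalysed aza-benzoin reaction to the amido sulfone A4, followed by desilylation.
Its weakest points would be three.
The aza-benzoin coupling would have to set the only stereocentre by catalyst control on an enolisable N-acyl aldimine, a substrate class with no enantioselective precedent, on the most advanced material and next to a ketone that lets base epimerise the new centre.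
The two furyllithium alkylations would be slow SN2 reactions on primary halides that compete with elimination and halogen–metal exchange, run twice in sequence on a volatile furan only to hang two unfunctionalised chains on a bought ring.
The hydroformylation would spend a pressure step and a linear/branched separation to add a single carbon.

Plan of the new route: the target is cut at C3–C4 (ketone carbon to chain) into an L-serine Weinreb amide, which brings C2 with its S configuration from the chiral pool, and a 10-(furyl)decyl Grignard reagent.
The furan (O1', C2' bearing the chain, C5' bearing propyl) is cut at O1'–C2', C2'–C3' and C4'–C5'. Because C3' and C4' both carry methyl, the C3'(CH3)=C4'(CH3) unit is the symmetrical alkyne but-2-yne, and C5' and C2' are the carbonyl carbons of butanal and of an 11-bromoundecanoyl amide.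
Divalent titanium turns the alkyne into a cis-but-2-ene-2,3-diyl dianion equivalent, so two acceptor carbons are joined through it: first butanal (giving a Z iodo allylic alcohol), then, after iodine–lithium exchange, the amide.
The resulting (Z)-γ-hydroxy enone closes and dehydrates to the furan in the same flask, so the only ring arises in mid-route from three acyclic pieces.
No furan is metallated or alkylated, no one-carbon homologation is needed, and no stereocentre is made by catalysis.

Key step: step 3

Assumption: N-acetyl-L-serine methyl ester is bought as the single L enantiomer. Primed locants refer to the furan, plain locants to the tridecane chain.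

Step 1
Reactants: 1 but-2-yne; 2 butanal
Product: 5 (2Z)-2-iodo-3-methylhept-2-en-4-ol (racemic), via titanacyclopropene 3 (not isolated), via oxatitanacyclopentene 4 (not isolated)
Conditions: Ti(OiPr)4 (1.3 equiv), i-PrMgCl (2.6 equiv), 1 (1.5 equiv), Et2O, −78 to −50 °C, 2 h; 2 (1.0 equiv), −78 to −50 °C, 1 h; I2 (2.0 equiv), −50 °C to rt; aq Na2S2O3
Reagents that add atoms: iodine, II
Why: In this titanium alkoxide-mediated reductive alkyne–aldehyde coupling, the Kulinkovich-type propene complex of divalent titanium exchanges propene for but-2-yne, the titanacyclopropene inserts butanal, and iodinolysis of the vinyl–titanium bond with retention should place iodine cis to the carbinol carbon because both were members of the five-membered titanacycle; the alkyne is symmetrical, so no regiochemical question arises, and the racemic carbinol centre is erased in step 3.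

Step 2
Reactants: 6 11-bromoundecanoic acid
Product: 8 11-bromo-N-methoxy-N-methylundecanamide, via 11-bromoundecanoyl chloride 7 (not isolated)
Conditions: (COCl)2 (1.2 equiv), DMF (cat.), CH2Cl2, 0 °C to rt, 2 h; concentrate; MeNHOMe·HCl (1.2 equiv), Et3N (2.5 equiv), CH2Cl2, 0 °C, 1 h
Reagents that add atoms: N,O-dimethylhydroxylamine hydrochloride, CNOC.Cl
Why: Standard Weinreb amide formation through the acid chloride, in which the primary bromide is inert to oxalyl chloride and to a short exposure to triethylamine at 0 °C.

Step 3
Reactants: 5 (2Z)-2-iodo-3-methylhept-2-en-4-ol; 8 11-bromo-N-methoxy-N-methylundecanamide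
Product: 12 2-(10-bromodecyl)-3,4-dimethyl-5-propylfuran, via dilithio alkoxide 9 (not isolated), via hydroxy enone 10 (not isolated), via cyclic hemiketal 11 (not isolated)
Conditions: 5 (1.2 equiv), MeLi (1.2 equiv), Et2O, −78 °C, 15 min; t-BuLi (2.4 equiv), −78 °C, 45 min; 8 (1.0 equiv), −78 to −20 °C, 2 h; sat. aq NH4Cl; then PPTS (5 mol %), CH2Cl2, rt, 1 h
Reagents that add atoms: none
Why: MeLi removes the hydroxyl proton and t-BuLi then exchanges iodine for lithium with retention of alkene geometry, giving the internally chelated γ-oxido vinyllithium 9 with lithium cis to the carbinol carbon, which adds to the Weinreb amide 8 to form a chelated tetrahedral adduct that releases the (Z)-γ-hydroxy enone 10 only on quench (halogen–lithium exchange followed by Weinreb ketone synthesis). The closest known reaction types are the acylation of dilithiated (Z)-3-iodoallylic alcohols and the acid-catalysed cyclodehydration of (Z)-γ-hydroxy enones to furans, the last stage shared with the Paal–Knorr synthesis. The furan closes at O1'–C2' by 5-exo-trig addition of the hydroxyl oxygen to the ketone carbonyl (hemiketal 11), and PPTS then ionises the allylic hemiketal to an oxocarbenium ion that loses H-5' and becomes aromatic, so the C2'–C3' bond and the ring are made in one flask. No stereocentre is created, and the racemic carbinol centre of 5 disappears on aromatisation. The step needs the Z geometry, which was fixed by the titanacycle of step 1 and holds hydroxyl and carbonyl cis so that cyclisation is the only outlet of 10, and it needs attack at the amide carbonyl in preference to the primary bromide, which is secured by adding 8 only after the second equivalent of t-BuLi has destroyed the tert-butyl iodide and by keeping the hindered vinyllithium at or below −20 °C, where SN2 displacement is slow. Three simple pieces, but-2-yne, butanal and an ω-bromo fatty amide, should thus give the fully substituted furan with its functionalised chain, with no regiochemical question because C3' and C4' carry the same substituent.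

Step 4
Reactants: 13 methyl (2S)-2-acetamido-3-hydroxypropanoate (N-acetyl-L-serine methyl ester)
Product: 14 methyl (2S)-2-acetamido-3-[(triethylsilyl)oxy]propanoate
Conditions: Et3SiCl (1.1 equiv), imidazole (2.0 equiv), CH2Cl2, 0 °C to rt, 2 h
Reagents that add atoms: chlorotriethylsilane, CC[Si](Cl)(CC)CC
Why: Imidazole-promoted silylation of the primary alcohol leaves the stereocentre untouched, and the triethylsilyl ether is chosen because it survives Grignard reagents yet falls to dilute acetic acid that spares the furan.

Step 5
Reactants: 14 methyl (2S)-2-acetamido-3-[(triethylsilyl)oxy]propanoate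
Product: 15 (2S)-2-acetamido-N-methoxy-N-methyl-3-[(triethylsilyl)oxy]propanamide
Conditions: MeNHOMe·HCl (2.0 equiv), i-PrMgCl (5.0 equiv), THF, −20 to 0 °C, 2 h; sat. aq NH4Cl
Reagents that add atoms: N,O-dimethylhydroxylamine hydrochloride, CNOC.Cl
Why: Direct ester aminolysis by the chloromagnesium amide of N,O-dimethylhydroxylamine needs no carboxyl activation (hence no azlactone), and the acetamide N–H is deprotonated first, which disfavours removal of the neighbouring α-hydrogen, so the S centre of L-serine should be kept.

Step 6
Reactants: 12 2-(10-bromodecyl)-3,4-dimethyl-5-propylfuran; 15 (2S)-2-acetamido-N-methoxy-N-methyl-3-[(triethylsilyl)oxy]propanamide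
Product: 17 N-[(2S)-13-(3,4-dimethyl-5-propylfuran-2-yl)-3-oxo-1-[(triethylsilyl)oxy]tridecan-2-yl]acetamide, via Grignard reagent 16 (not isolated)
Conditions: 12 (1.0 equiv), Mg turnings, THF, 40 °C, 2 h; separately 15 (1.3 equiv), i-PrMgCl (1.25 equiv), THF, −20 °C, 20 min; then 16, −20 to 0 °C, 3 h; sat. aq NH4Cl
Reagents that add atoms: none
Why: In this Weinreb ketone synthesis the amide is first converted into its N-magnesio salt so that the furyl-decyl Grignard reagent is not spent as a base and the α-hydrogen is shielded, the chelated tetrahedral adduct prevents over-addition, and the stereocentre comes unchanged from L-serine.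

Step 7
Reactants: 17 N-[(2S)-13-(3,4-dimethyl-5-propylfuran-2-yl)-3-oxo-1-[(triethylsilyl)oxy]tridecan-2-yl]acetamide
Product: 18 N-[(2S)-13-(3,4-dimethyl-5-propylfuran-2-yl)-1-hydroxy-3-oxotridecan-2-yl]acetamide (target)
Conditions: AcOH/THF/H2O (3:1:1), rt, 4 h
Reagents that add atoms: none
Why: Acid-catalysed solvolysis of a primary triethylsilyl ether under conditions expected to be too mild to open the tetraalkylfuran, to epimerise C2 or to dehydrate the β-hydroxy ketone.

Compound list
1 | but-2-yne | CC#CC | starting material
2 | butanal | CCCC=O | starting material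
3 | (η2-but-2-yne)titanium diisopropoxide (2,3-dimethyl-1,1-di(propan-2-yloxy)titanacyclopropene) | CC1=C(C)[Ti]1(OC(C)C)OC(C)C | intermediate
4 | 3,4-dimethyl-2,2-di(propan-2-yloxy)-5-propyl-1-oxa-2-titanacyclopent-3-ene (racemic) | CCCC1O[Ti](OC(C)C)(OC(C)C)C(C)=C1C | intermediate
5 | (2Z)-2-iodo-3-methylhept-2-en-4-ol (racemic) | CCCC(O)/C(C)=C(\I)C | intermediate
6 | 11-bromoundecanoic acid | OC(=O)CCCCCCCCCCBr | starting material
7 | 11-bromoundecanoyl chloride | ClC(=O)CCCCCCCCCCBr | intermediate
8 | 11-bromo-N-methoxy-N-methylundecanamide | CON(C)C(=O)CCCCCCCCCCBr | intermediate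
9 | lithium (2E)-2-lithio-3-methylhept-2-en-4-olate (racemic; lithium cis to the carbinol carbon) | CCCC(O[Li])/C(C)=C(\[Li])C | intermediate
10 | (5Z)-17-bromo-4-hydroxy-5,6-dimethylheptadec-5-en-7-one (racemic) | CCCC(O)/C(C)=C(\C(=O)CCCCCCCCCCBr)C | intermediate
11 | 2-(10-bromodecyl)-3,4-dimethyl-5-propyl-2,5-dihydrofuran-2-ol (mixture of stereoisomers) | CCCC1OC(O)(CCCCCCCCCCBr)C(C)=C1C | intermediate
12 | 2-(10-bromodecyl)-3,4-dimethyl-5-propylfuran | CCCc1oc(CCCCCCCCCCBr)c(C)c1C | intermediate
13 | methyl (2S)-2-acetamido-3-hydroxypropanoate (N-acetyl-L-serine methyl ester) | CC(=O)N[C@@H](CO)C(=O)OC | starting material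
14 | methyl (2S)-2-acetamido-3-[(triethylsilyl)oxy]propanoate | CC(=O)N[C@@H](CO[Si](CC)(CC)CC)C(=O)OC | intermediate
15 | (2S)-2-acetamido-N-methoxy-N-methyl-3-[(triethylsilyl)oxy]propanamide | CC(=O)N[C@@H](CO[Si](CC)(CC)CC)C(=O)N(C)OC | intermediate
16 | [10-(3,4-dimethyl-5-propylfuran-2-yl)decyl]magnesium bromide | CCCc1oc(CCCCCCCCCC[Mg]Br)c(C)c1C | intermediate
17 | N-[(2S)-13-(3,4-dimethyl-5-propylfuran-2-yl)-3-oxo-1-[(triethylsilyl)oxy]tridecan-2-yl]acetamide | CCCc1oc(CCCCCCCCCCC(=O)[C@H](CO[Si](CC)(CC)CC)NC(C)=O)c(C)c1C | intermediate
18 | N-[(2S)-13-(3,4-dimethyl-5-propylfuran-2-yl)-1-hydroxy-3-oxotridecan-2-yl]acetamide | CCCc1oc(CCCCCCCCCCC(=O)[C@H](CO)NC(C)=O)c(C)c1C | target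

Total step count: 7. Longest linear sequence: 4 steps (steps 1, 3, 6 and 7).

Steps most likely to fail

Step 3. The iodine–lithium exchange at the tetrasubstituted vinyl iodide may be incomplete, the hindered vinyllithium may deprotonate the Weinreb amide instead of adding to it, or it may attack the primary bromide. The fallback sets out from 5 and comes back at 12. The bought alkynol undec-10-yn-1-ol F1 would be converted by an Appel reaction (CBr4, PPh3, CH2Cl2, 0 °C) into 11-bromoundec-1-yne F2. F2 would be joined to 5 by Sonogashira coupling (PdCl2(PPh3)2, CuI, Et3N, THF, rt) to give (5Z)-17-bromo-5,6-dimethylheptadec-5-en-7-yn-4-ol F3. F3 would then be cycloisomerised (K2PdI4, 2 mol %, N,N-dimethylacetamide, 60 °C) by 5-exo-dig attack of the hydroxyl on the alkyne and an aromatising hydrogen shift to 12. In this variant C2' and the first chain carbon come from the alkyne, and no organolithium is used.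

Step 6. Grignard formation may give Wurtz-type homocoupling, and the addition may be accompanied by enolisation of the amide with loss of configuration at C2 or by β-elimination of the silyloxy group. The fallback sets out from 12 and 14 and comes back at 17. A Finkelstein exchange (NaI, acetone, reflux) would convert 12 into 2-(10-iododecyl)-3,4-dimethyl-5-propylfuran F4, and zinc insertion into F4 (Zn dust, THF, 40 °C) would give [10-(3,4-dimethyl-5-propylfuran-2-yl)decyl]zinc iodide F5. Ester 14 would be converted with Me3Al and ethanethiol (CH2Cl2, 0 °C to rt) into S-ethyl (2S)-2-acetamido-3-[(triethylsilyl)oxy]propanethioate F6. Fukuyama coupling of F6 with F5 (PdCl2(PPh3)2, 5 mol %, toluene/THF, rt) would give 17 under neutral, non-basic conditions that do not touch the α-hydrogen.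

Step 1. Ligand exchange with the volatile alkyne may be incomplete, the low-valent titanium may reduce butanal in a pinacol-type coupling, or the vinyl–titanium bond may be protonated before iodination. The fallback sets out from 2 and comes back at 5. Butanal and prop-1-ynylmagnesium bromide (THF, 0 °C) would give hept-2-yn-4-ol F7. Alkoxide-directed anti-carbomagnesiation of F7 (MeMgBr, 3 equiv, CuI, 10 mol %, THF, reflux) would deliver methyl to the alkyne carbon next to the carbinol and magnesium to the far carbon within a five-membered chelate. Iodine at −40 °C would then give 5 with iodine again cis to the carbinol carbon.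

Further compounds
F1 | step 3 | undec-10-yn-1-ol | C#CCCCCCCCCCO
F2 | step 3 | 11-bromoundec-1-yne | C#CCCCCCCCCCBr
F3 | step 3 | (5Z)-17-bromo-5,6-dimethylheptadec-5-en-7-yn-4-ol (racemic) | CCCC(O)/C(C)=C(\C#CCCCCCCCCCBr)C
F4 | step 6 | 2-(10-iododecyl)-3,4-dimethyl-5-propylfuran | CCCc1oc(CCCCCCCCCCI)c(C)c1C
F5 | step 6 | [10-(3,4-dimethyl-5-propylfuran-2-yl)decyl]zinc iodide | CCCc1oc(CCCCCCCCCC[Zn]I)c(C)c1C
F6 | step 6 | S-ethyl (2S)-2-acetamido-3-[(triethylsilyl)oxy]propanethioate | CCSC(=O)[C@H](CO[Si](CC)(CC)CC)NC(C)=O
F7 | step 1 | hept-2-yn-4-ol (racemic) | CC#CC(O)CCC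
A1 | direct plan | 3,4-dimethylfuran | Cc1cocc1C
A2 | direct plan | 2-(dec-9-en-1-yl)-3,4-dimethyl-5-propylfuran | CCCc1oc(CCCCCCCCC=C)c(C)c1C
A3 | direct plan | 11-(3,4-dimethyl-5-propylfuran-2-yl)undecanal | CCCc1oc(CCCCCCCCCCC=O)c(C)c1C
A4 | direct plan | N-{2-[(tert-butyldimethylsilyl)oxy]-1-[(4-methylphenyl)sulfonyl]ethyl}acetamide (racemic) | CC(=O)NC(CO[Si](C)(C)C(C)(C)C)S(=O)(=O)c1ccc(C)cc1
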